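The numbers are assumed; the rest is arithmetic.

Left-handed product can come from two sources: left-handed substrate charged as such, and right-handed substrate that crossed over before it was consumed.

in all of them: left-handed substrate 0.0020 M; partner 4.40 mM; racemization catalyst 10 µM; precatalyst 0.34 mM; impurity 9.0 µM; right-handed substrate 0.0020 M; time 1.0 min

|  | remark | temperature |
|---|---|---|
| alpha | at 25 °C until 30 s, from then on at 50 °C |  |
| theta |  | 25 °C |
| gamma |  | 50 °C |

    partner + free catalyst + left-handed substrate → free catalyst + left-handed product (k1 = 1.60 × 10⁶ /M²/s, Ea1 = 15.0 kJ/mol)
    partner + free catalyst + right-handed substrate → free catalyst + right-handed product (k2 = 7.79 × 10⁵ /M²/s, Ea2 = 15.0 kJ/mol)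
    left-handed substrate + racemization catalyst ⇌ right-handed substrate + racemization catalyst, rate k3*[racemization catalyst]*[left-handed substrate] forward; the back reaction follows from the equilibrium constant (k3 = 7990 /M/s, Ea3 = 14.0 kJ/mol)
    precatalyst → free catalyst (k4 = 0.00459 /s, Ea4 = 84.0 kJ/mol)
    racemization catalyst + impurity → spent catalyst (k5 = 1.62 × 10⁵ /M/s, Ea5 = 17.0 kJ/mol)
    (constants at 25 °C)

- free catalyst is single-handed; left-handed substrate and right-handed substrate are mirror images of each other, charged as a racemate, each of them at the stated concentration
- at 25 °C the constants are as listed, elsewhere as the activation energies make them

- the best flask by amount of left-handed product, in percent of the left-handed substrate and right-handed substrate together charged; "all alike" if 1.5 percentage points covers them all (alpha / theta / gamma / all alike)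
- amount of left-handed product at the end, in percent of the left-handed substrate and right-handed substrate together charged, alpha
- amount of left-handed product at the end, in percent of the left-handed substrate and right-handed substrate together charged, theta
- amount of left-handed product at the end, in percent of the left-handed substrate and right-handed substrate together charged, gamma

1. Floor. Once the substrate is used up, left-handed product equals the left-handed charge, 50.0% of the total, plus the net crossing. The left-handed form is consumed faster, so the net crossing runs towards it.

2. Ceiling. With instant crossing the two forms stay equal, and product forms in the ratio of the two coupling constants. This is the selectivity factor, 2.05, and it gives 67.3%.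

3. Crossing rate. The impurity takes up the racemization catalyst at first on a time constant of 0.617 s, but the two charges nearly match, so the tail runs on 6.17 s, shorter than the run, and 10.0% of that catalyst survives. After that tail the survivors give a crossing rate of 0.00799 /s, a time constant of 125 s, longer than the run.

4. Lag. In theta, free catalyst grows from nothing, steadily at first, so each substrate fades as the exponential of minus time squared. With partner at its full charge, left-handed substrate lasts about 13.5 s and right-handed substrate about 19.3 s, a lag of 5.84 s.

5. The leak. We define the leak as the crossing rate times the lag times the 50.0% of the charge that stands unmatched during the lag: 2.3 percentage points for theta. Partner falling to its floor, 9.09% of charge, stretches the times and gives 7.7 points. Theta's bracket is therefore 52.3% to 57.7%, and we hold alpha, the same flask for its first 30 s, to it too.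

6. Gamma. The factors 1.6, 14 and 1.5 shrink the lag and raise the crossing rate, so gamma's leak is 0.77 points to 2.6 points. But by this reckoning gamma's right-handed substrate lasts about 4.13 s, shorter than the tail, so more racemization catalyst than the surviving share stands through gamma's lag, and these two figures lean low. These brackets are wider than 1.5 points, so we name no winner by hand.

7. The forecast says all alike, with 53.1%, 52.7% and 51.9% for alpha, theta and gamma: “Heating speeds catalyst release far more than racemization, which shortens the window for that leakage”. Each of its numbers lies inside our bracket for that flask.

8. The simulation gives all alike: 53.2%, 52.6% and 52.1%. Theta still holds 0.946% as left-handed substrate.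

Gamma's gain over the floor is 2.1 points, inside our leak. Of the steps taken away, the coupling of right-handed substrate has the largest single effect on gamma: without it gamma ends at 75.5%, a change of 23 points, more than the 6.8 points from taking away the step in which the impurity consumes racemization catalyst. The forecast's gamma number would fail with more racemization catalyst, since the answer has moved 5 points at 15.5 µM. The neighbour of gamma charged with 4.0 × 10⁻⁵ M keeps 77.5% of it. There the leak reckons 24 points, more than the 17 points up to the ceiling, and that flask ends below the ceiling, at 63.2%.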